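**Strategy.** The trimethylcyclohexene ring carries a CH2–CH2 unit (C3–C4, carotenoid numbering) between the methyl-bearing sp2 carbon C5 and the stereogenic CH C2. Cutting both bonds that hold it (C4–C5, C2–C3) leaves C5–C6–C1–C2, which is written as a 2-silyloxy-1,3-diene: C6 as enol-ether carbon, C1 one methyl short. A catalytic enantioselective Diels–Alder reaction with acrolein, an ethylene equivalent, closes the ring, sets C2 and places an enol ether where the gem-dimethyl carbon and the polyene anchor are needed. Decarbonylation, regiospecific methylation and enol-triflate chemistry give a C15 phosphonium salt; Wittig reactions with crocetindialdehyde and an epoxide-derived acyclic C15 salt, then ester reduction, finish the C50 chain.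

Key step: step 3

Remarks on the chemistry (assumptions):
- Ring atoms are named by carotenoid numbering: C1 = CMe2, C2 = stereogenic CH, C5 = methyl-bearing sp2 carbon, C6 = ring carbon carrying the chain.
- Crocetindialdehyde and the o-tolyl-CBS oxazaborolidine are taken as purchasable.
- The diene must add to the Re face at C2 of bound acrolein. The (S)-configured catalyst is assumed to leave this face open; if the sense is the opposite, the (R)-catalyst is used and nothing else changes.
- The methyl-bearing stereocentre of compounds 6–12 is of no consequence: it becomes sp2 in step 8.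

**Ring end (steps 1–10)**

Step 1
Reactants: 1 2-methylpent-1-en-3-one; 2 4-(benzyloxy)but-1-ene
Product: 3 (4E)-7-(benzyloxy)-4-methylhept-4-en-3-one
Conditions: Hoveyda–Grubbs II (5 mol%), 1 (3 equiv), CH2Cl2, 40 °C
Reagents that add atoms: none
Why: Olefin cross-metathesis of a terminal alkene with a 1,1-disubstituted enone that does not homodimerise should give the trisubstituted enone as the favoured E isomer.

Step 2
Reactants: 3 (4E)-7-(benzyloxy)-4-methylhept-4-en-3-one
Product: 4 {[(2Z,4E)-7-(benzyloxy)-4-methylhepta-2,4-dien-3-yl]oxy}tri(propan-2-yl)silane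
Conditions: TIPSOTf (1.2 equiv), Et3N (2 equiv), CH2Cl2, 0 °C → rt
Reagents that add atoms: triisopropylsilyl trifluoromethanesulfonate CC(C)[Si](C(C)C)(C(C)C)OS(=O)(=O)C(F)(F)F
Why: Soft enolisation (O-silylation, then loss of an α′-proton of the ethyl group) should give the cross-conjugated 2-silyloxydiene, the Z enol ether being favoured because the methyl group avoids the alkenyl substituent.

Step 3
Reactants: 4 the (2Z,4E)-silyloxydiene; 5 acrolein (prop-2-enal)
Product: 6 (1S,2S,5R)-2-[2-(benzyloxy)ethyl]-3,5-dimethyl-4-{[tri(propan-2-yl)silyl]oxy}cyclohex-3-ene-1-carbaldehyde (all-cis)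
Conditions: (S)-o-tolyl-CBS oxazaborolidine (20 mol%), Tf2NH (17 mol%), 5 (3 equiv), CH2Cl2, −78 °C; chromatography
Reagents that add atoms: none
Why: The protonated oxazaborolidine binds the carbonyl oxygen of acrolein and lowers its LUMO, so that the electron-rich diene 4 adds in a concerted, asynchronous normal-demand [4+2] cycloaddition (catalytic enantioselective Diels–Alder reaction of a 2-silyloxydiene with an enal). The cyclohexene ring is closed by intermolecular [4+2] cycloaddition, suprafacial on both partners: the enol-ether terminus bonds to the acrolein β-carbon and the side-chain terminus to the α-carbon in the same step. The stereocentre that persists, the ring CH carrying the benzyloxyethyl group, is set by the catalyst, which shields the Si face at C2 of s-trans acrolein so that the diene adds endo to the Re face. The CHO- and CH3-bearing centres are transient (the first is excised in step 4, the second becomes sp2 in step 8) and follow from endo addition and from the outside position of both diene-terminus substituents. The step needs regio-, endo- and facial selectivity: the 2-silyloxy group makes the enol-ether terminus the nucleophilic end, reinforced by the alkyl group on the other terminus; secondary overlap with the coordinated formyl group favours endo; the catalyst provides the facial bias. Regio- and exo-isomers are diastereomers and are removed by chromatography, so the enantiomeric purity of the ring rests on facial discrimination alone.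

Step 4
Reactants: 6 the cycloadduct aldehyde
Product: 7 {[(3R,6R)-3-[2-(benzyloxy)ethyl]-2,6-dimethylcyclohex-1-en-1-yl]oxy}tri(propan-2-yl)silane
Conditions: [Rh(dppp)2]Cl (5 mol%), diglyme, 160 °C, Ar sweep
Reagents that add atoms: none
Why: Tsuji–Wilkinson decarbonylation (formyl C–H oxidative addition, CO extrusion, C–H reductive elimination) should remove the activating formyl group under neutral conditions that spare the TIPS enol ether and the stereocentre.

Step 5
Reactants: 7 the TIPS enol ether
Product: 8 (3R,6R)-3-[2-(benzyloxy)ethyl]-2,2,6-trimethylcyclohexan-1-one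
Conditions: TASF (1.2 equiv), MeI (5 equiv), THF, −78 → 0 °C
Reagents that add atoms: iodomethane CI
Why: Fluoride-induced desilylation should give the enolate only at the former enol-ether double bond, and its C-methylation (regiospecific alkylation of a silyl enol ether) creates the quaternary gem-dimethyl carbon without a new stereocentre.

Step 6
Reactants: 8 the benzyl ether ketone
Product: 9 (3R,6R)-3-(2-hydroxyethyl)-2,2,6-trimethylcyclohexan-1-one
Conditions: H2 (1 atm), 10% Pd/C, EtOAc, rt
Reagents that add atoms: none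
Why: Hydrogenolysis of the benzyl ether should proceed without reduction of the hindered ketone.

Step 7
Reactants: 9 the hydroxy ketone; 10 ethyl 2-(triphenyl-λ5-phosphanylidene)propanoate
Product: 12 ethyl (2E)-2-methyl-4-[(1R,4R)-2,2,4-trimethyl-3-oxocyclohexyl]but-2-enoate, via keto aldehyde 11 (not isolated)
Conditions: TEMPO (10 mol%), PhI(OAc)2 (1.1 equiv), CH2Cl2, rt; then 10 (1.3 equiv), rt → 40 °C
Reagents that add atoms: none
Why: Selective TEMPO/PhI(OAc)2 oxidation of the primary alcohol and trapping of the aldehyde in the same flask by the stabilised α-methyl ylide (one-pot oxidation–Wittig olefination) should give the E trisubstituted enoate, while the hindered ketone does not react.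

Step 8
Reactants: 12 the keto enoate
Product: 13 ethyl (2E)-2-methyl-4-[(1R)-2,2,4-trimethyl-3-{[(trifluoromethyl)sulfonyl]oxy}cyclohex-3-en-1-yl]but-2-enoate
Conditions: Tf2O (1.3 equiv), 2,6-di-tert-butyl-4-methylpyridine (1.5 equiv), CH2Cl2, 0 °C → rt
Reagents that add atoms: trifluoromethanesulfonic anhydride O=S(=O)(OS(=O)(=O)C(F)(F)F)C(F)(F)F
Why: Enol triflate formation under Stang conditions (O-triflation, then loss of the only α-proton) avoids a strong base that would deprotonate the enoate, and the double bond can only form toward the methyl-bearing carbon because the other α-carbon is quaternary.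

Step 9
Reactants: 13 the vinyl triflate
Product: 14 ethyl (2E)-4-[(1R)-3-(hydroxymethyl)-2,2,4-trimethylcyclohex-3-en-1-yl]-2-methylbut-2-enoate
Conditions: Bu3SnCH2OH (1.5 equiv), Pd(PPh3)4 (10 mol%), LiCl (3 equiv), 1,4-dioxane, 100 °C
Reagents that add atoms: (tributylstannyl)methanol OC[Sn](CCCC)(CCCC)CCCC
Why: Stille (Kosugi–Migita) hydroxymethylation, by oxidative addition of the triflate, LiCl-assisted transfer of CH2OH from tin and reductive elimination, should give the allylic alcohol with the ring double bond in place.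

Step 10
Reactants: 14 the allylic alcohol
Product: 15 ({(5R)-5-[(2E)-4-ethoxy-3-methyl-4-oxobut-2-en-1-yl]-2,6,6-trimethylcyclohex-1-en-1-yl}methyl)triphenylphosphonium bromide
Conditions: Ph3P·HBr (1.05 equiv), CH2Cl2, rt
Reagents that add atoms: triphenylphosphine hydrobromide [Br-].[PH+](c1ccccc1)(c1ccccc1)c1ccccc1
Why: Acid ionisation of the allylic alcohol and capture of the allyl cation by PPh3 at its primary terminus (standard carotenoid phosphonium-salt formation) should leave the ester and the stereocentre untouched.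

**Acyclic end (steps 11–18)**

Step 11
Reactants: 16 3-methylbut-2-en-1-ol (prenol)
Product: 17 [(2R)-3,3-dimethyloxiran-2-yl]methanol
Conditions: Ti(OiPr)4 (5 mol%), D-(−)-diisopropyl tartrate (7 mol%), t-BuOOH (2 equiv), 4 Å MS, CH2Cl2, −20 °C; non-aqueous work-up
Reagents that add atoms: tert-butyl hydroperoxide CC(C)(C)OO
Why: Sharpless asymmetric epoxidation, in which the Ti–D-(−)-tartrate catalyst delivers oxygen to the alkene face that gives the 2R epoxide (reagent control).

Step 12
Reactants: 17 the (R)-epoxy alcohol; 18 allylmagnesium bromide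
Product: 19 (2S)-3-methyl-2-(prop-2-en-1-yl)butane-1,3-diol
Conditions: 18 (3 equiv), CuI (10 mol%), THF/Et2O, −40 → −10 °C; aq. NH4Cl
Reagents that add atoms: none
Why: Copper-catalysed Grignard opening of the 2,3-epoxy alcohol by SN2 attack at C2 (C3 is fully substituted) with inversion should turn the R epoxide carbon into the S carbon of the 1,3-diol.

Step 13
Reactants: 19 the allyl diol; 20 2-methylbut-2-ene
Product: 21 (2S)-3-methyl-2-(3-methylbut-2-en-1-yl)butane-1,3-diol
Conditions: Grubbs II (3 mol%), 20 (large excess), CH2Cl2, 40 °C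
Reagents that add atoms: none
Why: Cross-metathesis with 2-methylbut-2-ene converts the allyl into the prenyl group, tolerates free hydroxyl groups and does not involve the stereocentre.

Step 14
Reactants: 21 the prenyl diol
Product: 22 (2S)-3-methyl-2-(3-methylbut-2-en-1-yl)butane-1,3-diol bis(triethylsilyl) ether
Conditions: TESOTf (2.5 equiv), 2,6-lutidine (4 equiv), CH2Cl2, −78 → 0 °C
Reagents that add atoms: triethylsilyl trifluoromethanesulfonate CC[Si](CC)(CC)OS(=O)(=O)C(F)(F)F
Why: Silyl triflate with 2,6-lutidine silylates both the primary and the hindered tertiary hydroxyl group.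

Step 15
Reactants: 22 the bis-TES ether
Product: 23 (2R)-5-methyl-2-{2-[(triethylsilyl)oxy]propan-2-yl}hex-4-enal
Conditions: (COCl)2 (4 equiv), DMSO (8 equiv), CH2Cl2, −78 → −40 °C; Et3N, −78 → 0 °C
Reagents that add atoms: none
Why: Swern conditions cleave and oxidise a primary TES ether directly to the aldehyde while the tertiary TES ether cannot react (selective Swern oxidation of a primary silyl ether); the protected β-oxygen and low temperature guard the α-stereocentre against retro-aldol cleavage and epimerisation.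

Step 16
Reactants: 23 the α-branched aldehyde; 24 ethyl (2E)-4-(diethoxyphosphoryl)-3-methylbut-2-enoate
Product: 25 ethyl (2E,4E,6S)-3,7-dimethyl-6-(3-methylbut-2-en-1-yl)-7-[(triethylsilyl)oxy]octa-2,4-dienoate
Conditions: 24 (1.5 equiv), LiHMDS (1.4 equiv), THF/DMPU, −78 → −20 °C
Reagents that add atoms: none
Why: Horner–Wadsworth–Emmons olefination with the vinylogous phosphonate should give the (2E,4E)-dienoate, with the new disubstituted double bond E and the α-stereocentre of the aldehyde preserved at low temperature.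

Step 17
Reactants: 25 the dienoate
Product: 26 (2E,4E,6S)-3,7-dimethyl-6-(3-methylbut-2-en-1-yl)-7-[(triethylsilyl)oxy]octa-2,4-dien-1-ol
Conditions: DIBAL-H (2.5 equiv), CH2Cl2, −78 °C; Rochelle salt
Reagents that add atoms: none
Why: DIBAL-H reduces the conjugated ester 1,2 to the allylic alcohol without touching the diene or the silyl ether.

Step 18
Reactants: 26 the dienol
Product: 27 [(2E,4E,6S)-7-hydroxy-3,7-dimethyl-6-(3-methylbut-2-en-1-yl)octa-2,4-dien-1-yl]triphenylphosphonium bromide
Conditions: Ph3P·HBr (1.1 equiv), MeOH, 0 °C → rt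
Reagents that add atoms: triphenylphosphine hydrobromide [Br-].[PH+](c1ccccc1)(c1ccccc1)c1ccccc1
Why: Ph3P·HBr ionises the dienylic alcohol and PPh3 captures the pentadienyl cation at its primary terminus (phosphonium-salt formation), while the acidic methanol should also cleave the tertiary TES ether; the stereocentre is not part of the cation.

**Assembly (steps 19–21)**

Step 19
Reactants: 15 the ring phosphonium bromide; 28 crocetindialdehyde, (2E,4E,6E,8E,10E,12E,14E)-2,6,11,15-tetramethylhexadeca-2,4,6,8,10,12,14-heptaenedial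
Product: 29 ethyl (2E)-2-methyl-4-{(1R)-2,2,4-trimethyl-3-[(1E,3E,5E,7E,9E,11E,13E,15E)-3,7,12,16-tetramethyl-17-oxoheptadeca-1,3,5,7,9,11,13,15-octaen-1-yl]cyclohex-3-en-1-yl}but-2-enoate
Conditions: 28 (3 equiv, excess recovered), NaOEt (1.1 equiv), EtOH/CH2Cl2, 0 °C → rt
Reagents that add atoms: none
Why: Wittig olefination of the allylic ylide with one formyl group of the dialdehyde used in excess (statistical mono-olefination) forms C7=C8, E being favoured by the bulk of the trimethylcyclohexenyl group.

Step 20
Reactants: 29 the C35 aldehyde; 27 the acyclic phosphonium bromide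
Product: 30 C50 ester: the target skeleton, all-E, (2R,2′S), with the ring side chain as (E)-CH2CH=C(CH3)CO2Et
Conditions: 27 (1.3 equiv), NaOEt (2.5 equiv), EtOH/CH2Cl2, 0 °C → rt; then heptane, 90 °C (E/Z equilibration), crystallisation
Reagents that add atoms: none
Why: The second Wittig olefination joins the acyclic end at C7′=C8′, and the E/Z mixture at the new disubstituted double bond should converge on the all-E polyene by the thermal isomerisation usual for carotenoids.

Step 21
Reactants: 30 the C50 ester
Product: 31 the target, CNP0286110.1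
Conditions: DIBAL-H (4 equiv), CH2Cl2/THF, −78 °C; Rochelle salt, dim light
Reagents that add atoms: none
Why: DIBAL-H reduces the conjugated ethyl ester 1,2 to the primary allylic alcohol; the polyene, the tertiary alcohol (as its aluminate) and both stereocentres are unaffected.

**Compound list**

1 | 2-methylpent-1-en-3-one | CCC(=O)C(C)=C | starting material
2 | 4-(benzyloxy)but-1-ene | C=CCCOCc1ccccc1 | starting material
3 | (4E)-7-(benzyloxy)-4-methylhept-4-en-3-one | CCC(=O)/C(C)=C/CCOCc1ccccc1 | intermediate
4 | {[(2Z,4E)-7-(benzyloxy)-4-methylhepta-2,4-dien-3-yl]oxy}tri(propan-2-yl)silane | C/C=C(/C(C)=C/CCOCc1ccccc1)O[Si](C(C)C)(C(C)C)C(C)C | intermediate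
5 | acrolein | C=CC=O | starting material
6 | (1S,2S,5R)-2-[2-(benzyloxy)ethyl]-3,5-dimethyl-4-{[tri(propan-2-yl)silyl]oxy}cyclohex-3-ene-1-carbaldehyde | C[C@@H]1C[C@H](C=O)[C@H](CCOCc2ccccc2)C(C)=C1O[Si](C(C)C)(C(C)C)C(C)C | intermediate
7 | {[(3R,6R)-3-[2-(benzyloxy)ethyl]-2,6-dimethylcyclohex-1-en-1-yl]oxy}tri(propan-2-yl)silane | C[C@@H]1CC[C@H](CCOCc2ccccc2)C(C)=C1O[Si](C(C)C)(C(C)C)C(C)C | intermediate
8 | (3R,6R)-3-[2-(benzyloxy)ethyl]-2,2,6-trimethylcyclohexan-1-one | C[C@@H]1CC[C@H](CCOCc2ccccc2)C(C)(C)C1=O | intermediate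
9 | (3R,6R)-3-(2-hydroxyethyl)-2,2,6-trimethylcyclohexan-1-one | C[C@@H]1CC[C@H](CCO)C(C)(C)C1=O | intermediate
10 | ethyl 2-(triphenyl-λ5-phosphanylidene)propanoate | CCOC(=O)C(C)=P(c1ccccc1)(c1ccccc1)c1ccccc1 | starting material
11 | 2-[(1R,4R)-2,2,4-trimethyl-3-oxocyclohexyl]acetaldehyde | C[C@@H]1CC[C@H](CC=O)C(C)(C)C1=O | intermediate
12 | ethyl (2E)-2-methyl-4-[(1R,4R)-2,2,4-trimethyl-3-oxocyclohexyl]but-2-enoate | C[C@@H]1CC[C@H](C/C=C(\C)C(=O)OCC)C(C)(C)C1=O | intermediate
13 | ethyl (2E)-2-methyl-4-[(1R)-2,2,4-trimethyl-3-{[(trifluoromethyl)sulfonyl]oxy}cyclohex-3-en-1-yl]but-2-enoate | CCOC(=O)/C(C)=C/C[C@H]1CCC(C)=C(OS(=O)(=O)C(F)(F)F)C1(C)C | intermediate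
14 | ethyl (2E)-4-[(1R)-3-(hydroxymethyl)-2,2,4-trimethylcyclohex-3-en-1-yl]-2-methylbut-2-enoate | CCOC(=O)/C(C)=C/C[C@H]1CCC(C)=C(CO)C1(C)C | intermediate
15 | ({(5R)-5-[(2E)-4-ethoxy-3-methyl-4-oxobut-2-en-1-yl]-2,6,6-trimethylcyclohex-1-en-1-yl}methyl)triphenylphosphonium bromide | CCOC(=O)/C(C)=C/C[C@H]1CCC(C)=C(C[P+](c2ccccc2)(c2ccccc2)c2ccccc2)C1(C)C.[Br-] | intermediate
16 | 3-methylbut-2-en-1-ol (prenol) | CC(C)=CCO | starting material
17 | [(2R)-3,3-dimethyloxiran-2-yl]methanol | OC[C@H]1OC1(C)C | intermediate
18 | allylmagnesium bromide | C=CC[Mg]Br | starting material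
19 | (2S)-3-methyl-2-(prop-2-en-1-yl)butane-1,3-diol | C=CC[C@@H](CO)C(C)(C)O | intermediate
20 | 2-methylbut-2-ene | CC=C(C)C | starting material
21 | (2S)-3-methyl-2-(3-methylbut-2-en-1-yl)butane-1,3-diol | CC(C)=CC[C@@H](CO)C(C)(C)O | intermediate
22 | (2S)-3-methyl-2-(3-methylbut-2-en-1-yl)butane-1,3-diol bis(triethylsilyl) ether | CC(C)=CC[C@@H](CO[Si](CC)(CC)CC)C(C)(C)O[Si](CC)(CC)CC | intermediate
23 | (2R)-5-methyl-2-{2-[(triethylsilyl)oxy]propan-2-yl}hex-4-enal | CC(C)=CC[C@@H](C=O)C(C)(C)O[Si](CC)(CC)CC | intermediate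
24 | ethyl (2E)-4-(diethoxyphosphoryl)-3-methylbut-2-enoate | CCOC(=O)/C=C(\C)CP(=O)(OCC)OCC | starting material
25 | ethyl (2E,4E,6S)-3,7-dimethyl-6-(3-methylbut-2-en-1-yl)-7-[(triethylsilyl)oxy]octa-2,4-dienoate | CC(C)=CC[C@@H](/C=C/C(C)=C/C(=O)OCC)C(C)(C)O[Si](CC)(CC)CC | intermediate
26 | (2E,4E,6S)-3,7-dimethyl-6-(3-methylbut-2-en-1-yl)-7-[(triethylsilyl)oxy]octa-2,4-dien-1-ol | CC(C)=CC[C@@H](/C=C/C(C)=C/CO)C(C)(C)O[Si](CC)(CC)CC | intermediate
27 | [(2E,4E,6S)-7-hydroxy-3,7-dimethyl-6-(3-methylbut-2-en-1-yl)octa-2,4-dien-1-yl]triphenylphosphonium bromide | CC(C)=CC[C@@H](/C=C/C(C)=C/C[P+](c1ccccc1)(c1ccccc1)c1ccccc1)C(C)(C)O.[Br-] | intermediate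
28 | crocetindialdehyde, (2E,4E,6E,8E,10E,12E,14E)-2,6,11,15-tetramethylhexadeca-2,4,6,8,10,12,14-heptaenedial | O=C/C(C)=C/C=C/C(C)=C/C=C/C=C(C)/C=C/C=C(C)/C=O | starting material
29 | ethyl (2E)-2-methyl-4-{(1R)-2,2,4-trimethyl-3-[(all-E)-3,7,12,16-tetramethyl-17-oxoheptadeca-1,3,5,7,9,11,13,15-octaen-1-yl]cyclohex-3-en-1-yl}but-2-enoate | O=C/C(C)=C/C=C/C(C)=C/C=C/C=C(C)/C=C/C=C(C)/C=C/C1=C(C)CC[C@H](C/C=C(\C)C(=O)OCC)C1(C)C | intermediate
30 | C50 ethyl ester (target with CO2Et in place of CH2OH), all-E, (2R,2′S) | CC(C)=CC[C@@H](/C=C/C(C)=C/C=C/C(C)=C/C=C/C(C)=C/C=C/C=C(C)/C=C/C=C(C)/C=C/C1=C(C)CC[C@H](C/C=C(\C)C(=O)OCC)C1(C)C)C(C)(C)O | intermediate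
31 | CNP0286110.1 | CC(C)=CC[C@@H](/C=C/C(C)=C/C=C/C(C)=C/C=C/C(C)=C/C=C/C=C(C)/C=C/C=C(C)/C=C/C1=C(C)CC[C@H](C/C=C(\C)CO)C1(C)C)C(C)(C)O | target

**Step count.** Total: 21 steps. Longest linear sequence: 13 steps (steps 1–10, 19, 20, 21).

**Steps most likely to fail**

Step 3. The strongly acidic catalyst may divert the hindered, fully substituted silyloxydiene into an open-chain Mukaiyama–Michael adduct, or facial and regiochemical discrimination may be insufficient. The fallback replaces catalyst control by auxiliary control and sets out from 4. Cycloaddition with (4R)-3-acryloyl-4-benzyl-1,3-oxazolidin-2-one (C=CC(=O)N1[C@H](Cc2ccccc2)COC1=O) and Et2AlCl in CH2Cl2 at −78 °C would give the imide adduct F1; the benzyl group of the chelated imide shields the Si face of the acryloyl α-carbon. LiOH/H2O2 would release the carboxylic acid F2. Coupling with N-hydroxypyridine-2-thione (DCC) would give the thiohydroxamate ester F3, and its photolysis with t-BuSH (Barton decarboxylation) comes back to the route at 7.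

Step 5. Desilylation of the hindered TIPS enol ether may be slow, and the free enolate may suffer proton transfer (loss of regiochemistry) or O-methylation. The fallback avoids enolate alkylation and sets out from 7. Simmons–Smith cyclopropanation of the enol ether (Et2Zn, CH2I2, CH2Cl2) on the face opposite the two cis substituents would give the siloxycyclopropane F4. Fluoride-induced ring opening (TBAF, THF; cyclopropanolate, homoenolate, protonation) turns the cyclopropane CH2 into the second methyl group and comes back at 8.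

Step 9. Transfer of the hydroxymethyl group from tin to the hindered tetrasubstituted vinyl-palladium may be too slow, so that reduction or decomposition of the triflate takes over. The fallback sets out from 13 and replaces transmetalation by CO insertion. Reductive carbonylation (Pd(OAc)2, dppp, CO, Et3SiH, Et3N, DMF, 70 °C) would give the enal F5, and Luche reduction (NaBH4, CeCl3, MeOH, 0 °C), which leaves the enoate alone, comes back at 14.

**Further compounds**

F1 | step 3 | (4R)-4-benzyl-3-{[(1S,2S,5R)-2-[2-(benzyloxy)ethyl]-3,5-dimethyl-4-{[tri(propan-2-yl)silyl]oxy}cyclohex-3-en-1-yl]carbonyl}-1,3-oxazolidin-2-one | C[C@@H]1C[C@H](C(=O)N2[C@H](Cc3ccccc3)COC2=O)[C@H](CCOCc2ccccc2)C(C)=C1O[Si](C(C)C)(C(C)C)C(C)C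
F2 | step 3 | (1S,2S,5R)-2-[2-(benzyloxy)ethyl]-3,5-dimethyl-4-{[tri(propan-2-yl)silyl]oxy}cyclohex-3-ene-1-carboxylic acid | C[C@@H]1C[C@H](C(=O)O)[C@H](CCOCc2ccccc2)C(C)=C1O[Si](C(C)C)(C(C)C)C(C)C
F3 | step 3 | 2-thioxopyridin-1(2H)-yl ester of F2 (Barton ester) | C[C@@H]1C[C@H](C(=O)On2ccccc2=S)[C@H](CCOCc2ccccc2)C(C)=C1O[Si](C(C)C)(C(C)C)C(C)C
F4 | step 5 | 5-[2-(benzyloxy)ethyl]-2,6-dimethyl-1-{[tri(propan-2-yl)silyl]oxy}bicyclo[4.1.0]heptane, cyclopropane anti to the methyl and benzyloxyethyl groups | C[C@@H]1CC[C@H](CCOCc2ccccc2)[C@@]2(C)C[C@@]12O[Si](C(C)C)(C(C)C)C(C)C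
F5 | step 9 | ethyl (2E)-4-[(1R)-3-formyl-2,2,4-trimethylcyclohex-3-en-1-yl]-2-methylbut-2-enoate | CCOC(=O)/C(C)=C/C[C@H]1CCC(C)=C(C=O)C1(C)C
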